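Ring cannot rise in a flask for as long as more of it is lost than made, and the winter flask, which is the flask asked about, read 28% at 80.0 min but 17% at 120 min.

| flask | substrate | activator | temperature | remark | time |
|---|---|---|---|---|---|
| winter | 10 mM | 10 mM | 70 °C | the very flask that is asked about, followed so far |  |
| spring | 15 mM | 10 mM | 65 °C | run made earlier |  |
| flask | 10 mM | 10.0 mM | 70 °C |  | 2.0 h |

| run | time / min | ring / % | substrate / % |
|---|---|---|---|
| winter | 10.0 | 7 | 46 |
| winter | 15.0 | 10 | 35 |
| winter | 25.0 | 18 | 24 |
| winter | 40.0 | 24 | 13 |
| winter | 80.0 | 28 | 3 |
| winter | 120 | 17 | 1 |
| spring | 20.0 | 7 | 45 |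
| spring | 40.0 | 12 | 28 |
| spring | 60.0 | 16 | 22 |
| spring | 80.0 | 19 | 16 |
| spring | 90.0 | 20 | 17 |
| spring | 120 | 19 | 17 |

(each reading ± 1.5 percentage points)

- red: at 2.0 h add activator, 50.0% of the amount charged, then wait 2.0 h
- violet: change nothing and wait 2.0 h more
- green: at 2.0 h take out 90% of the ring then present, then wait 2.0 h
- amber: at 2.0 h raise the temperature by 20 K, then wait 2.0 h

- removed ring is counted in
- the numbers in the tables scatter by 1.5 percentage points (one standard deviation)
- additions bring no volume worth counting

1. ring, in percent of the substrate first charged, at 2.0 h
2. the option that brings most further ring ("none" if no option brings more than 2 percentage points) (red / violet / green / amber / none)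
3. ring present, with what was taken out counted in, in percent of the substrate first charged, after green
4. ring present, with what was taken out counted in, in percent of the substrate first charged, after amber

From those two readings I carry one quantity: the half-fall time, in which c_ring halves on the falling side of its peak, with whatever still feeds the ring counted in. It is an apparent first-order half-life, and here it reads 55.6 min, a reading that carries the scatter of 1.5 percentage points. For the winter flask at 2.0 h I commit to the last reading, 17%.

Now I turn the question round. At this pace the further 2.0 h keeps 22.4% of the ring, so for waiting to pay, new ring would have to replace a loss of 13 points and then add the margin of 2 points. Green asks less, because the 10.0% left behind loses 1.3 points, but new ring must still cover that and the margin. The substrate reading of 1% cannot tell whether what is left of the substrate covers that loss, since the two differ by 0.30 points and a reading scatters by 1.5 points. I judge the feed, seen or unseen, too small to clear the margin as well and name no option, though for green this is a judgement, not a reading.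

The forecast gives 17.5% now, none as the best option, 19% after green and 7% after amber, and says “Waiting loses ring, and heating loses it faster”.

The flask gives 19.7% at 2.0 h, none as the best option, 20.2% after green and 0% after amber.

    substrate + activator → activated form (k = 10.1 M⁻¹ min⁻¹, Ea = 74.0 kJ mol⁻¹)
    activated form → ring (k = 0.0239 min⁻¹, Ea = 93.0 kJ mol⁻¹)
    substrate + activated form → open dimer (k = 2.32 M⁻¹ min⁻¹, Ea = 66.0 kJ mol⁻¹)
    ring → over-reaction product (k = 0.0180 min⁻¹, Ea = 100 kJ mol⁻¹)
    (constants at 70 °C)

Carried from 19.7%, the half-fall time of 55.6 min gives a loss of 15 points over the further 2.0 h, and violet loses 15 points. At 2.00 h ring is made at 0.464 of the rate at which it is used up, less than the loss. The neighbouring flask is the same flask read at 8.0 h, so its further 6.00 h are 6.47 half-fall times, and these take 19.7% down to 0.221%. That flask holds 0.140% of ring.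

Readings and results stem from a simulated flask from invented constants.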